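# Proposed total synthesis of CNP0185870.1 by aryne annulation of a silyl-masked phenol lactone

## Analysis of the target

The target is a dibenzo[b,f]oxepine: ring A (C1–C4, C4a, C11a) and ring B (C5a, C6–C9, C9a) are joined by the ether oxygen O5 and by the C10=C11 double bond (oxepine ring C). A dihydropyran (ring D: O1' on C10, C2', C3', C4' on C11) is fused across C10–C11, so C10=C11 is a tetrasubstituted enol ether. Ring A carries a prenyl group at C2 and a hydroxyl at C3; ring B carries one hydroxyl at C7, meta to O5 and para to C10. The two stereocentres are adjacent in ring D: C2' (S) is a quaternary ether carbon bearing methyl and 4-methylpent-3-enyl, and C3' (S) is a secondary carbinol whose hydroxyl is cis to the homoprenyl chain. The enol ether is acid-sensitive, because protonation at C11 gives a C10 oxocarbenium ion stabilised by O1' and by the para-oxygenated ring B. The ortho-prenylphenol of ring A closes to a chroman in acid, and the two trisubstituted alkenes rule out hydrogenation and strong electrophiles. The difficulty lies in closing a seven-membered ring between two differently substituted arenes with C10 at the enol ether oxidation level, next to a quaternary stereocentre, and with three hydroxyls that need separate handling. The strategy rests on ring B: O5 (on C5a) and C10 (on C9a) sit on neighbouring carbons, the pattern an aryne produces when a nucleophile adds to one carbon and an electrophile is captured at the other.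

## Retrosynthetic reasoning

**Protecting groups and the chlorine (34 from 33, 31 and 30).** No skeletal bond is cut here. The C3' silyl ether of 33 is removed last by fluoride, so that the final step is not acidic. The two phenolic acetals of 31 are removed one step earlier by silyl transfer instead of protic acid. The chlorine at C9 of 30 is a control element of the key step and is taken out by palladium-catalysed transfer hydrogenolysis, which leaves the alkenes alone.

**Ring C (30 from 19 and 26).** The O5–C5a and C10–C9a bonds are cut, the two bonds ring B makes to the rest of the molecule. This frees ring B as aryne 28 and turns C10 into the carbonyl of δ-lactone 19, whose ring oxygen is already O1'. The cut is made here because it is the only one that separates the two arenes completely while keeping both stereocentres and the C10 oxidation level in one fragment. Forward, the ring A phenoxide must add to the aryne carbon that becomes C5a, and the aryl anion at C9a must then attack the lactone carbonyl. A chlorine next to the triple bond enforces this orientation; the alkoxy group at C7 is too remote to do so. The phenol of 19 is kept as a silyl ether, so that fluoride releases phenoxide and aryne together and no phenolic proton is present to quench the aryl anion.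

**Lactone (19 from 18, and 18 from 7 and 16).** The C10–O1' acyl bond is cut first (lactonisation of a tertiary alkoxide onto a methyl ester), then the C4'–C11 bond (enolate alkylation). C11 is benzylic and alpha to the ester, so it is the natural nucleophile, and C4' is a primary carbon. The secondary oxygen at C3' must carry its bulky silyl group before the ester meets a free hydroxyl, otherwise the five-membered lactone would form. C4' is beta-branched and beta-oxygenated, so the leaving group in 16 is a triflate. C11 is left uncontrolled because it becomes sp2.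

**Stereocentres (16 from 15, 14, 12, 11, 9 and nerol 8).** The 1,2-diol of 11 is the anti-diol of the Z-alkene of 8. It is reached by reagent-controlled epoxidation of the allylic alcohol, which also selects the 2,3-alkene over the 6,7-alkene, followed by a Payne shift that inverts C2 and opening at C1. The three hydroxyls of 11 are primary, secondary and tertiary and are told apart by size alone: pivalate on the primary (12), bulky silyl on the secondary, small silyl on the tertiary (14), then release of the primary (15).

**Ring A (7 from 6, 5, 4, 3, 2 and 1).** The two ring A oxygens need different masks, fluoride-labile at C4a and fluoride-stable at C3. In aldehyde 1 the hydroxyl ortho to the formyl group is hydrogen-bonded, so the para hydroxyl is alkylated alone (2). The free hydroxyl then directs bromine para to itself, to the future prenyl position (3). After silylation (4) and Stille prenylation (5), the formyl carbon is extended by one carbon to the acetate through enol ether 6. A diphenolic arylacetic acid would be a shorter start, but its hydroxyls cannot be differentiated cleanly.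

**Aryne precursor (26 from 23, 22, 21 and 20).** Either placement of silicon and triflate on the two aryne carbons gives the same aryne 28. The isomer with the triflate flanked by chlorine and silicon is chosen because it comes from a phenol by two ortho halogenations and a retro-Brook shift, each with unambiguous regiochemistry. Mono-protected hydroquinone 21 supplies the oxygen para to the phenol, which ends at C7.

## Alternatives that were turned down

**Alternative 1:** Ring A is cut open and built from an acyclic chain. Mild acid would unmask the aldehyde of the trioxo acetal A2, and base would then close and aromatise it by intramolecular aldol condensation to the prenylated resorcinol ketone A1.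

- For: the prenyl group and both phenols arrive in fixed positions without halogenation or cross-coupling. On this point it is stronger than the chosen route, which spends five steps dressing a bought benzene ring.
- Against: a chain with three ketones and several enolisable methylenes has competing aldol, Claisen and pyrone closures, and A2 is itself long to make and unstable. A1 also still lacks C10, ring B, ring C and ring D, and has C11 at the ketone level where the target needs it as an alkene carbon.
- Comparison: the chosen strategy buys both arenes and uses its key step on the seven-membered ring, the hard part that alternative 1 leaves open.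

**Alternative 2:** The O1'–C2' and C4'–C3' bonds of ring D are cut. A chiral Lewis acid would promote an inverse-demand oxadiene cycloaddition between the exocyclic enone A4 and the Z-alkenylboronate A5 to give the C3' boronate A3, and C–B oxidation with retention would give the carbinol.

- For: ring D, the enol ether and both stereocentres would form in one catalytic asymmetric step, the relative configuration following from the alkene geometry. For ring D this is more convergent than the chosen route, which needs eight steps from nerol 8 to reach lactone 19.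
- Against: A5 is a trisubstituted alkene without a donor group, a poor partner for an oxadiene that is itself deactivated by two alkoxyarenes. The oxygen must bond to the fully substituted carbon, A4 offers the catalyst only one binding point, and as an exocyclic enone it is prone to dimerise. A4 also already contains ring C, so the oxepine problem is moved, not solved.
- Comparison: the chosen strategy gives up the catalytic step for stereocentres set by a dependable epoxidation, and it builds ring C itself.

**Alternative 3:** The C11–aryl bond and the O1'–C10 bond are cut. An aryl-λ3-iodane would activate the exocyclic alkene of alkylidenexanthene A7, the tertiary hydroxyl would add to C9, and ring A would shift to the exocyclic carbon, giving the protected target A6.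

- For: xanthenes are easy to assemble, and rings C and D would form in one operation with the enol ether in place. In bond count per step it equals the chosen key step.
- Against: two aryl groups on C9 can migrate, and the choice between them rests only on a pivalate versus a silyl ether. The electrophilic iodine reagent must also select one alkene out of three and spare two electron-rich arenes, and simple alkoxy-iodination without the shift is a likely competitor.
- Comparison: in the chosen strategy the regiochemistry is fixed by a chlorine next to the aryne and no oxidant meets the alkenes.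

Key step: step 19

Remark: C11 epimers (compounds 17–19, 27, 29) are carried as mixtures because C11 ends as an sp2 carbon; locants follow the dibenzo[b,f]oxepine core with primed locants for pyran ring D, which is fused through O1'–C10 and C4'–C11.

## Route

Step 1
Reactants: 1 2,4-dihydroxybenzaldehyde
Product: 2 2-hydroxy-4-(methoxymethoxy)benzaldehyde
Conditions: MOMCl (1.05 equiv), K2CO3, acetone, 0 °C to rt
Reagents that add atoms: chloromethyl methyl ether, COCCl
Why: Williamson O-alkylation; the 2-hydroxyl is held in a hydrogen bond to the formyl oxygen and is the weaker nucleophile, so one equivalent of electrophile should go to the 4-hydroxyl.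

Step 2
Reactants: 2 2-hydroxy-4-(methoxymethoxy)benzaldehyde
Product: 3 5-bromo-2-hydroxy-4-(methoxymethoxy)benzaldehyde
Conditions: NBS, MeCN, 0 °C
Reagents that add atoms: N-bromosuccinimide, O=C1CCC(=O)N1Br
Why: Electrophilic aromatic bromination; the free hydroxyl directs para, the acetal oxygen ortho and the formyl group meta, all to C5, while C3 between the two oxygens is shielded.

Step 3
Reactants: 3 5-bromo-2-hydroxy-4-(methoxymethoxy)benzaldehyde
Product: 4 5-bromo-2-(tert-butyldimethylsilyloxy)-4-(methoxymethoxy)benzaldehyde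
Conditions: TBSCl, imidazole, DMF, rt
Reagents that add atoms: tert-butyldimethylsilyl chloride, CC(C)(C)[Si](C)(C)Cl
Why: Imidazole-promoted silylation of the phenol; this silyl ether is the fluoride-labile mask that releases the ring A phenoxide in step 19, and it keeps the phenol out of the ylide and enolate steps.

Step 4
Reactants: 4 5-bromo-2-(tert-butyldimethylsilyloxy)-4-(methoxymethoxy)benzaldehyde
Product: 5 2-(tert-butyldimethylsilyloxy)-4-(methoxymethoxy)-5-(3-methylbut-2-en-1-yl)benzaldehyde
Conditions: Bu3SnCH2CH=CMe2, Pd(PPh3)4 (5 mol %), toluene, 100 °C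
Reagents that add atoms: tributyl(3-methylbut-2-en-1-yl)stannane, CCCC[Sn](CCCC)(CCCC)CC=C(C)C
Why: Stille coupling; after transmetalation of the allylic stannane, reductive elimination at the less substituted allyl terminus should give the linear prenyl arene, and the neutral conditions spare aldehyde, acetal and silyl ether.

Step 5
Reactants: 5 2-(tert-butyldimethylsilyloxy)-4-(methoxymethoxy)-5-(3-methylbut-2-en-1-yl)benzaldehyde
Product: 6 tert-butyl{5-(methoxymethoxy)-2-(2-methoxyethenyl)-4-(3-methylbut-2-en-1-yl)phenoxy}dimethylsilane (E/Z mixture)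
Conditions: Ph3P(CH2OMe)Cl, KN(SiMe3)2, THF, −78 to 0 °C
Reagents that add atoms: (methoxymethyl)triphenylphosphonium chloride, COC[P+](c1ccccc1)(c1ccccc1)c1ccccc1.[Cl-]
Why: Wittig olefination with the methoxymethylene ylide; both enol ether isomers converge in step 6, and the non-nucleophilic amide base should leave the aryl silyl ether intact.

Step 6
Reactants: 6 tert-butyl{5-(methoxymethoxy)-2-(2-methoxyethenyl)-4-(3-methylbut-2-en-1-yl)phenoxy}dimethylsilane
Product: 7 methyl 2-[2-(tert-butyldimethylsilyloxy)-4-(methoxymethoxy)-5-(3-methylbut-2-en-1-yl)phenyl]acetate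
Conditions: pyridinium chlorochromate (C5H5NH[CrO3Cl]), NaOAc, 4 Å molecular sieves, CH2Cl2, rt
Reagents that add atoms: pyridinium chlorochromate, [O-][Cr](=O)(=O)Cl.c1cc[nH+]cc1
Why: Chlorochromate oxidation of an enol ether to the ester, which completes the one-carbon homologation of the aldehyde; the enol ether is far more nucleophilic than the prenyl alkene, and the acetate buffer protects the acetal.

Step 7
Reactants: 8 nerol, (2Z)-3,7-dimethylocta-2,6-dien-1-ol
Product: 9 [(2R,3S)-3-methyl-3-(4-methylpent-3-en-1-yl)oxiran-2-yl]methanol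
Conditions: Ti(OiPr)4 (cat.), D-(−)-diisopropyl tartrate (cat.), t-BuOOH, 4 Å molecular sieves, CH2Cl2, −20 °C
Reagents that add atoms: tert-butyl hydroperoxide, CC(C)(C)OO
Why: Sharpless asymmetric epoxidation; the titanium tartrate binds the allylic alcohol, so only the 2,3-alkene reacts, and the D-(−)-tartrate delivers oxygen to the face that gives the (2R,3S)-epoxide, which fixes the future C2' as S.

Step 8
Reactants: 9 [(2R,3S)-3-methyl-3-(4-methylpent-3-en-1-yl)oxiran-2-yl]methanol
Product: 11 (2S,3S)-3,7-dimethyloct-6-ene-1,2,3-triol, via terminal epoxide 10 (not isolated)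
Conditions: 0.5 M NaOH, t-BuOH/H2O, 75 °C
Reagents that add atoms: water, O
Why: Payne rearrangement followed by hydroxide opening; the C1 alkoxide displaces the epoxide oxygen at C2 with inversion, which sets the future C3' as S, and hydroxide then opens epoxide 10 at its primary carbon, the only unhindered site, without touching the tertiary centre.

Step 9
Reactants: 11 (2S,3S)-3,7-dimethyloct-6-ene-1,2,3-triol
Product: 12 (2S,3S)-2,3-dihydroxy-3,7-dimethyloct-6-en-1-yl 2,2-dimethylpropanoate
Conditions: PivCl (1.05 equiv), pyridine, CH2Cl2, −20 to 0 °C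
Reagents that add atoms: pivaloyl chloride, CC(C)(C)C(=O)Cl
Why: Sterically controlled acylation; the bulky acid chloride should esterify the primary hydroxyl much faster than the secondary one next to a quaternary carbon, and a pivalate does not migrate.

Step 10
Reactants: 12 (2S,3S)-2,3-dihydroxy-3,7-dimethyloct-6-en-1-yl 2,2-dimethylpropanoate
Product: 14 (2S,3S)-3,7-dimethyl-2-(triisopropylsilyloxy)-3-(trimethylsilyloxy)oct-6-en-1-yl 2,2-dimethylpropanoate, via secondary triisopropylsilyl ether 13 (not isolated)
Conditions: TIPSOTf, 2,6-lutidine, CH2Cl2, 0 °C to rt; then TMSOTf, 0 °C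
Reagents that add atoms: triisopropylsilyl trifluoromethanesulfonate, CC(C)[Si](OS(=O)(=O)C(F)(F)F)(C(C)C)C(C)C; trimethylsilyl trifluoromethanesulfonate, C[Si](C)(C)OS(=O)(=O)C(F)(F)F
Why: Silylation with silyl triflates; the bulky reagent should react at the secondary hydroxyl and not at the tertiary one, which the small reagent then caps in the same flask. The secondary silyl ether is what later forces lactonisation onto the tertiary oxygen.

Step 11
Reactants: 14 (2S,3S)-3,7-dimethyl-2-(triisopropylsilyloxy)-3-(trimethylsilyloxy)oct-6-en-1-yl 2,2-dimethylpropanoate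
Product: 15 (2S,3S)-3,7-dimethyl-2-(triisopropylsilyloxy)-3-(trimethylsilyloxy)oct-6-en-1-ol
Conditions: i-Bu2AlH, CH2Cl2, −78 °C; sodium potassium tartrate work-up
Reagents that add atoms: none
Why: Reductive cleavage of the pivalate by the aluminium hydride at low temperature should free the primary alcohol without touching either silyl ether or causing silyl migration.

Step 12
Reactants: 15 (2S,3S)-3,7-dimethyl-2-(triisopropylsilyloxy)-3-(trimethylsilyloxy)oct-6-en-1-ol
Product: 16 (2S,3S)-3,7-dimethyl-2-(triisopropylsilyloxy)-3-(trimethylsilyloxy)oct-6-en-1-yl trifluoromethanesulfonate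
Conditions: Tf2O, 2,6-lutidine, CH2Cl2, −78 °C; used at once
Reagents that add atoms: trifluoromethanesulfonic anhydride, O=S(=O)(OS(=O)(=O)C(F)(F)F)C(F)(F)F
Why: Sulfonylation of the primary alcohol; a triflate is chosen because this carbon is beta-branched and beta-oxygenated, and a halide or tosylate would be displaced too slowly by a stabilised enolate.

Step 13
Reactants: 7 methyl 2-[2-(tert-butyldimethylsilyloxy)-4-(methoxymethoxy)-5-(3-methylbut-2-en-1-yl)phenyl]acetate; 16 (2S,3S)-3,7-dimethyl-2-(triisopropylsilyloxy)-3-(trimethylsilyloxy)oct-6-en-1-yl trifluoromethanesulfonate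
Product: 18 methyl (4S,5S)-2-[2-(tert-butyldimethylsilyloxy)-4-(methoxymethoxy)-5-(3-methylbut-2-en-1-yl)phenyl]-5-hydroxy-5,9-dimethyl-4-(triisopropylsilyloxy)dec-8-enoate (C2 epimers), via trimethylsilyl ether 17 (not isolated)
Conditions: LiN(SiMe3)2, THF, −78 °C; then 16, −78 to −20 °C; then 1 M HCl, THF, 0 °C
Reagents that add atoms: none
Why: Alkylation of the lithium ester enolate (SN2 at the primary triflate) forms the C4'–C11 bond at a temperature where silyl migration from the aryl oxygen to the enolate should be slow. Dilute acid in the work-up hydrolyses only the labile tertiary trimethylsilyl ether; the new centre C11 is not controlled and need not be.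

Step 14
Reactants: 18 methyl (4S,5S)-2-[2-(tert-butyldimethylsilyloxy)-4-(methoxymethoxy)-5-(3-methylbut-2-en-1-yl)phenyl]-5-hydroxy-5,9-dimethyl-4-(triisopropylsilyloxy)dec-8-enoate
Product: 19 (5S,6S)-3-[2-(tert-butyldimethylsilyloxy)-4-(methoxymethoxy)-5-(3-methylbut-2-en-1-yl)phenyl]-6-methyl-6-(4-methylpent-3-en-1-yl)-5-(triisopropylsilyloxy)oxan-2-one (C3 epimers)
Conditions: t-BuMgCl (1.2 equiv), THF, 0 °C to rt; NH4Cl quench
Reagents that add atoms: none
Why: Lactonisation through the magnesium alkoxide (intramolecular transesterification, as when Grignard additions to δ-keto esters give δ-lactones directly); the hindered Grignard base should deprotonate oxygen and not C11. The six-membered ring must form on the tertiary oxygen because the secondary one is silylated, and chloromagnesium methoxide is too weak a nucleophile to cleave the aryl silyl ether.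

Step 15
Reactants: 20 hydroquinone
Product: 21 4-(methoxymethoxy)phenol
Conditions: MOMCl (0.5 equiv relative to 20), K2CO3, acetone, 0 °C to rt, under N2
Reagents that add atoms: chloromethyl methyl ether, COCCl
Why: Statistical mono-alkylation of a symmetrical diphenol, run with the diphenol in excess; unreacted 20 is washed out with water.

Step 16
Reactants: 21 4-(methoxymethoxy)phenol
Product: 22 2-chloro-4-(methoxymethoxy)phenol
Conditions: NCS, DMF, rt
Reagents that add atoms: N-chlorosuccinimide, O=C1CCC(=O)N1Cl
Why: Electrophilic aromatic chlorination; the free hydroxyl is the stronger director and its para position is blocked, so chlorine should enter ortho to it.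

Step 17
Reactants: 22 2-chloro-4-(methoxymethoxy)phenol
Product: 23 2-bromo-6-chloro-4-(methoxymethoxy)phenol
Conditions: NBS, CH2Cl2, 0 °C
Reagents that add atoms: N-bromosuccinimide, O=C1CCC(=O)N1Br
Why: Electrophilic aromatic bromination at the remaining position ortho to the hydroxyl; bromine comes after chlorine so that the more reactive halogenating agent meets the less activated ring.

Step 18
Reactants: 23 2-bromo-6-chloro-4-(methoxymethoxy)phenol
Product: 26 2-chloro-4-(methoxymethoxy)-6-(trimethylsilyl)phenyl trifluoromethanesulfonate, via aryl trimethylsilyl ether 24 (not isolated), via lithium phenoxide 25 (not isolated)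
Conditions: (Me3Si)2NH, THF, 65 °C, then evaporation; n-BuLi, THF, −78 °C; Tf2O, −78 to 0 °C
Reagents that add atoms: hexamethyldisilazane, C[Si](C)(C)N[Si](C)(C)C; trifluoromethanesulfonic anhydride, O=S(=O)(OS(=O)(=O)C(F)(F)F)C(F)(F)F
Why: O-silylation, bromine–lithium exchange with retro-Brook (1,3 O-to-C) silyl shift, then triflation of the phenoxide, the standard way to ortho-silylaryl triflates; exchange should be selective for bromine over chlorine and faster than any deprotonation.

Step 19
Reactants: 19 (5S,6S)-3-[2-(tert-butyldimethylsilyloxy)-4-(methoxymethoxy)-5-(3-methylbut-2-en-1-yl)phenyl]-6-methyl-6-(4-methylpent-3-en-1-yl)-5-(triisopropylsilyloxy)oxan-2-one; 26 2-chloro-4-(methoxymethoxy)-6-(trimethylsilyl)phenyl trifluoromethanesulfonate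
Product: 30 (2'S,3'S)-9-chloro-3,7-bis(methoxymethoxy)-2'-methyl-2'-(4-methylpent-3-en-1-yl)-2-(3-methylbut-2-en-1-yl)-3'-(triisopropylsilyloxy)-3',4'-dihydro-2'H-pyrano[2',3':10,11]dibenzo[b,f]oxepine, via cesium phenoxide 27 (not isolated), via aryne 28 (not isolated), via hemiketal 29 (not isolated)
Conditions: CsF (5 equiv), 18-crown-6 (cat.), THF, 65 °C, 26 (1.3 equiv) added slowly; H2O quench; then pyridinium p-toluenesulfonate (cat.), 4 Å molecular sieves, CH2Cl2, rt
Reagents that add atoms: none
Why: Proposed new method: fluoride cleaves the aryl silyl ether of 19 to phenoxide 27 and converts 26 into aryne 28; the phenoxide oxygen adds to the aryne carbon remote from chlorine (O5–C5a bond), the aryl anion formed beside chlorine attacks the lactone carbonyl (C10–C9a bond) to give the alkoxide of hemiketal 29, and the pyridinium salt then removes water across C10–C11. The closest known reaction type is the fluoride-triggered annulation of arynes with ortho-hydroxyaryl esters and ketones, which gives xanthones and 9-hydroxyxanthenes by the same O-arylation and acyl capture; new here are the tether one atom longer and a lactone as acyl acceptor whose ring oxygen is kept. Ring C closes by 7-exo-trig attack of the aryl carbanion on the C10 carbonyl, while ring D is already present as the lactone and only changes from ester to ketal to enol ether. No stereocentre is created: C2' and C3' are spectators and the C11 epimers of 19 converge because C11 becomes sp2. The step needs oxygen to bond to the aryne carbon meta to chlorine; the inductively withdrawing chlorine beside the triple bond makes that carbon the more electrophilic one and places the developing negative charge next to itself, whereas the alkoxy group, not adjacent to the triple bond, has little influence. The silyl mask leaves no phenolic proton to quench the aryl anion, THF is a poorer proton donor than acetonitrile, and slow addition of 26 keeps the aryne from arylating the product alkoxide. Dehydration can only go towards C11, the one hydrogen-bearing carbon next to C10, and is favoured by conjugation with both arenes.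

Step 20
Reactants: 30 (2'S,3'S)-9-chloro-3,7-bis(methoxymethoxy)-2'-methyl-2'-(4-methylpent-3-en-1-yl)-2-(3-methylbut-2-en-1-yl)-3'-(triisopropylsilyloxy)-3',4'-dihydro-2'H-pyrano[2',3':10,11]dibenzo[b,f]oxepine
Product: 31 (2'S,3'S)-3,7-bis(methoxymethoxy)-2'-methyl-2'-(4-methylpent-3-en-1-yl)-2-(3-methylbut-2-en-1-yl)-3'-(triisopropylsilyloxy)-3',4'-dihydro-2'H-pyrano[2',3':10,11]dibenzo[b,f]oxepine
Conditions: Pd(OAc)2 (10 mol %), PCy3 (20 mol %), HCO2Na, DMF, 100 °C
Reagents that add atoms: none
Why: Palladium-catalysed transfer hydrogenolysis of the aryl chloride (oxidative addition helped by the electron-rich bulky phosphine, formate as hydride donor with loss of CO2); trisubstituted alkenes and the tetrasubstituted enol ether should not react, and no hydrogen gas is used.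

Step 21
Reactants: 31 (2'S,3'S)-3,7-bis(methoxymethoxy)-2'-methyl-2'-(4-methylpent-3-en-1-yl)-2-(3-methylbut-2-en-1-yl)-3'-(triisopropylsilyloxy)-3',4'-dihydro-2'H-pyrano[2',3':10,11]dibenzo[b,f]oxepine
Product: 33 (2'S,3'S)-2'-methyl-2'-(4-methylpent-3-en-1-yl)-2-(3-methylbut-2-en-1-yl)-3'-(triisopropylsilyloxy)-3',4'-dihydro-2'H-pyrano[2',3':10,11]dibenzo[b,f]oxepine-3,7-diol, via bis(trimethylsilyl) aryl ether 32 (not isolated)
Conditions: TMSOTf, 2,2'-bipyridyl, CH2Cl2, 0 °C to rt; then H2O
Reagents that add atoms: none
Why: Acetal cleavage by silyl transfer; the silyl triflate–bipyridyl complex turns aryl methoxymethyl ethers into aryl silyl ethers without free protic acid, and water then hydrolyses these. The hindered secondary silyl ether should stay, and the absence of strong acid protects the enol ether and the ortho-prenylphenol.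

Step 22
Reactants: 33 (2'S,3'S)-2'-methyl-2'-(4-methylpent-3-en-1-yl)-2-(3-methylbut-2-en-1-yl)-3'-(triisopropylsilyloxy)-3',4'-dihydro-2'H-pyrano[2',3':10,11]dibenzo[b,f]oxepine-3,7-diol
Product: 34 (2'S,3'S)-2'-methyl-2'-(4-methylpent-3-en-1-yl)-2-(3-methylbut-2-en-1-yl)-3',4'-dihydro-2'H-pyrano[2',3':10,11]dibenzo[b,f]oxepine-3,7,3'-triol (CNP0185870.1)
Conditions: Bu4NF, AcOH, THF, rt to 40 °C
Reagents that add atoms: none
Why: Fluoride cleavage of the silyl ether under acetic acid buffering; the last step is not acidic enough to touch the enol ether or the prenylphenol and leaves both stereocentres alone.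

## Compound list

1 | 2,4-dihydroxybenzaldehyde | O=Cc1ccc(O)cc1O | starting material
2 | 2-hydroxy-4-(methoxymethoxy)benzaldehyde | O=Cc1ccc(OCOC)cc1O | intermediate
3 | 5-bromo-2-hydroxy-4-(methoxymethoxy)benzaldehyde | O=Cc1cc(Br)c(OCOC)cc1O | intermediate
4 | 5-bromo-2-(tert-butyldimethylsilyloxy)-4-(methoxymethoxy)benzaldehyde | O=Cc1cc(Br)c(OCOC)cc1O[Si](C)(C)C(C)(C)C | intermediate
5 | 2-(tert-butyldimethylsilyloxy)-4-(methoxymethoxy)-5-(3-methylbut-2-en-1-yl)benzaldehyde | O=Cc1cc(CC=C(C)C)c(OCOC)cc1O[Si](C)(C)C(C)(C)C | intermediate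
6 | tert-butyl{5-(methoxymethoxy)-2-(2-methoxyethenyl)-4-(3-methylbut-2-en-1-yl)phenoxy}dimethylsilane (E/Z mixture) | COC=Cc1cc(CC=C(C)C)c(OCOC)cc1O[Si](C)(C)C(C)(C)C | intermediate
7 | methyl 2-[2-(tert-butyldimethylsilyloxy)-4-(methoxymethoxy)-5-(3-methylbut-2-en-1-yl)phenyl]acetate | COC(=O)Cc1cc(CC=C(C)C)c(OCOC)cc1O[Si](C)(C)C(C)(C)C | intermediate
8 | nerol, (2Z)-3,7-dimethylocta-2,6-dien-1-ol | CC(C)=CCC/C(C)=C\CO | starting material
9 | [(2R,3S)-3-methyl-3-(4-methylpent-3-en-1-yl)oxiran-2-yl]methanol | CC(C)=CCC[C@]1(C)O[C@@H]1CO | intermediate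
10 | (2S)-6-methyl-2-[(2S)-oxiran-2-yl]hept-5-en-2-ol | CC(C)=CCC[C@](C)(O)[C@@H]1CO1 | intermediate
11 | (2S,3S)-3,7-dimethyloct-6-ene-1,2,3-triol | CC(C)=CCC[C@](C)(O)[C@@H](O)CO | intermediate
12 | (2S,3S)-2,3-dihydroxy-3,7-dimethyloct-6-en-1-yl 2,2-dimethylpropanoate | CC(C)=CCC[C@](C)(O)[C@@H](O)COC(=O)C(C)(C)C | intermediate
13 | (2S,3S)-3-hydroxy-3,7-dimethyl-2-(triisopropylsilyloxy)oct-6-en-1-yl 2,2-dimethylpropanoate | CC(C)=CCC[C@](C)(O)[C@@H](O[Si](C(C)C)(C(C)C)C(C)C)COC(=O)C(C)(C)C | intermediate
14 | (2S,3S)-3,7-dimethyl-2-(triisopropylsilyloxy)-3-(trimethylsilyloxy)oct-6-en-1-yl 2,2-dimethylpropanoate | CC(C)=CCC[C@](C)(O[Si](C)(C)C)[C@@H](O[Si](C(C)C)(C(C)C)C(C)C)COC(=O)C(C)(C)C | intermediate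
15 | (2S,3S)-3,7-dimethyl-2-(triisopropylsilyloxy)-3-(trimethylsilyloxy)oct-6-en-1-ol | CC(C)=CCC[C@](C)(O[Si](C)(C)C)[C@@H](O[Si](C(C)C)(C(C)C)C(C)C)CO | intermediate
16 | (2S,3S)-3,7-dimethyl-2-(triisopropylsilyloxy)-3-(trimethylsilyloxy)oct-6-en-1-yl trifluoromethanesulfonate | CC(C)=CCC[C@](C)(O[Si](C)(C)C)[C@@H](O[Si](C(C)C)(C(C)C)C(C)C)COS(=O)(=O)C(F)(F)F | intermediate
17 | methyl (4S,5S)-2-[2-(tert-butyldimethylsilyloxy)-4-(methoxymethoxy)-5-(3-methylbut-2-en-1-yl)phenyl]-5,9-dimethyl-4-(triisopropylsilyloxy)-5-(trimethylsilyloxy)dec-8-enoate (C2 epimers) | CC(C)=CCC[C@](C)(O[Si](C)(C)C)[C@@H](O[Si](C(C)C)(C(C)C)C(C)C)CC(C(=O)OC)c1cc(CC=C(C)C)c(OCOC)cc1O[Si](C)(C)C(C)(C)C | intermediate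
18 | methyl (4S,5S)-2-[2-(tert-butyldimethylsilyloxy)-4-(methoxymethoxy)-5-(3-methylbut-2-en-1-yl)phenyl]-5-hydroxy-5,9-dimethyl-4-(triisopropylsilyloxy)dec-8-enoate (C2 epimers) | CC(C)=CCC[C@](C)(O)[C@@H](O[Si](C(C)C)(C(C)C)C(C)C)CC(C(=O)OC)c1cc(CC=C(C)C)c(OCOC)cc1O[Si](C)(C)C(C)(C)C | intermediate
19 | (5S,6S)-3-[2-(tert-butyldimethylsilyloxy)-4-(methoxymethoxy)-5-(3-methylbut-2-en-1-yl)phenyl]-6-methyl-6-(4-methylpent-3-en-1-yl)-5-(triisopropylsilyloxy)oxan-2-one (C3 epimers) | CC(C)=CCC[C@]1(C)OC(=O)C(C[C@@H]1O[Si](C(C)C)(C(C)C)C(C)C)c1cc(CC=C(C)C)c(OCOC)cc1O[Si](C)(C)C(C)(C)C | intermediate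
20 | hydroquinone | Oc1ccc(O)cc1 | starting material
21 | 4-(methoxymethoxy)phenol | COCOc1ccc(O)cc1 | intermediate
22 | 2-chloro-4-(methoxymethoxy)phenol | COCOc1ccc(O)c(Cl)c1 | intermediate
23 | 2-bromo-6-chloro-4-(methoxymethoxy)phenol | COCOc1cc(Br)c(O)c(Cl)c1 | intermediate
24 | [2-bromo-6-chloro-4-(methoxymethoxy)phenoxy]trimethylsilane | COCOc1cc(Br)c(O[Si](C)(C)C)c(Cl)c1 | intermediate
25 | lithium 2-chloro-4-(methoxymethoxy)-6-(trimethylsilyl)phenoxide | COCOc1cc([Si](C)(C)C)c([O-])c(Cl)c1.[Li+] | intermediate
26 | 2-chloro-4-(methoxymethoxy)-6-(trimethylsilyl)phenyl trifluoromethanesulfonate | COCOc1cc([Si](C)(C)C)c(OS(=O)(=O)C(F)(F)F)c(Cl)c1 | intermediate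
27 | cesium 2-[(5S,6S)-6-methyl-6-(4-methylpent-3-en-1-yl)-2-oxo-5-(triisopropylsilyloxy)oxan-3-yl]-5-(methoxymethoxy)-4-(3-methylbut-2-en-1-yl)phenoxide | CC(C)=CCC[C@]1(C)OC(=O)C(C[C@@H]1O[Si](C(C)C)(C(C)C)C(C)C)c1cc(CC=C(C)C)c(OCOC)cc1[O-].[Cs+] | intermediate
28 | 3-chloro-5-(methoxymethoxy)benzyne (triple bond C1–C2, chlorine on C3) | COCOC1=CC#CC(Cl)=C1 | intermediate
29 | hemiketal of 30: (2'S,3'S)-9-chloro-10-hydroxy-3,7-bis(methoxymethoxy)-2'-methyl-2'-(4-methylpent-3-en-1-yl)-2-(3-methylbut-2-en-1-yl)-3'-(triisopropylsilyloxy)-10,11,3',4'-tetrahydro-2'H-pyrano[2',3':10,11]dibenzo[b,f]oxepine (C10 and C11 epimers) | CC(C)=CCC[C@]1(C)OC2(O)C(C[C@@H]1O[Si](C(C)C)(C(C)C)C(C)C)c1cc(CC=C(C)C)c(OCOC)cc1Oc1cc(OCOC)cc(Cl)c12 | intermediate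
30 | (2'S,3'S)-9-chloro-3,7-bis(methoxymethoxy)-2'-methyl-2'-(4-methylpent-3-en-1-yl)-2-(3-methylbut-2-en-1-yl)-3'-(triisopropylsilyloxy)-3',4'-dihydro-2'H-pyrano[2',3':10,11]dibenzo[b,f]oxepine | CC(C)=CCC[C@]1(C)OC2=C(C[C@@H]1O[Si](C(C)C)(C(C)C)C(C)C)c1cc(CC=C(C)C)c(OCOC)cc1Oc1cc(OCOC)cc(Cl)c12 | intermediate
31 | (2'S,3'S)-3,7-bis(methoxymethoxy)-2'-methyl-2'-(4-methylpent-3-en-1-yl)-2-(3-methylbut-2-en-1-yl)-3'-(triisopropylsilyloxy)-3',4'-dihydro-2'H-pyrano[2',3':10,11]dibenzo[b,f]oxepine | CC(C)=CCC[C@]1(C)OC2=C(C[C@@H]1O[Si](C(C)C)(C(C)C)C(C)C)c1cc(CC=C(C)C)c(OCOC)cc1Oc1cc(OCOC)ccc12 | intermediate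
32 | (2'S,3'S)-2'-methyl-2'-(4-methylpent-3-en-1-yl)-2-(3-methylbut-2-en-1-yl)-3'-(triisopropylsilyloxy)-3,7-bis(trimethylsilyloxy)-3',4'-dihydro-2'H-pyrano[2',3':10,11]dibenzo[b,f]oxepine | CC(C)=CCC[C@]1(C)OC2=C(C[C@@H]1O[Si](C(C)C)(C(C)C)C(C)C)c1cc(CC=C(C)C)c(O[Si](C)(C)C)cc1Oc1cc(O[Si](C)(C)C)ccc12 | intermediate
33 | (2'S,3'S)-2'-methyl-2'-(4-methylpent-3-en-1-yl)-2-(3-methylbut-2-en-1-yl)-3'-(triisopropylsilyloxy)-3',4'-dihydro-2'H-pyrano[2',3':10,11]dibenzo[b,f]oxepine-3,7-diol | CC(C)=CCC[C@]1(C)OC2=C(C[C@@H]1O[Si](C(C)C)(C(C)C)C(C)C)c1cc(CC=C(C)C)c(O)cc1Oc1cc(O)ccc12 | intermediate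
34 | (2'S,3'S)-2'-methyl-2'-(4-methylpent-3-en-1-yl)-2-(3-methylbut-2-en-1-yl)-3',4'-dihydro-2'H-pyrano[2',3':10,11]dibenzo[b,f]oxepine-3,7,3'-triol (CNP0185870.1) | CC(C)=CCC[C@]1(C)OC2=C(C[C@@H]1O)c1cc(CC=C(C)C)c(O)cc1Oc1cc(O)ccc12 | target

## Step count and least certain steps

Total: 22 steps. Longest linear sequence: 12 steps (steps 1–6 or 7–12, then 13, 14, 19, 20, 21, 22).

**Step 19 (key step, proposed new method).** The aryl anion formed after O-arylation may be lost before it closes the seven-membered ring. It can take the acidic C11 proton through a transition state of similar size, or it can expel the neighbouring chloride and form a second aryne. Over-arylation of the product alkoxide by excess aryne is a lesser risk.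

The fallback uses known reactions and runs from 19 to 31, which also makes step 20 unnecessary. Commercial 4-bromo-3-chlorophenol is protected with chloromethyl methyl ether and iPr2NEt to give 1-bromo-2-chloro-4-(methoxymethoxy)benzene F1. Magnesium insertion (Mg, LiCl, THF) gives [2-chloro-4-(methoxymethoxy)phenyl]magnesium bromide F2. This is added to lactone 19 with LaCl3·2LiCl at −40 °C to give the 2-aryl lactol F3. Pyridinium p-toluenesulfonate with molecular sieves dehydrates it to the C10-aryl enol ether F4, in which the ring holds the two arenes cis. Bu4NF at 0 °C frees the ring A phenol F5. Intramolecular palladium-catalysed diaryl ether formation (Pd(OAc)2, 2-di-tert-butylphosphino-2',4',6'-triisopropylbiphenyl, K3PO4, toluene, 100 °C) then closes ring C and gives 31.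

**Step 4.** The allyl unit may couple at its substituted end, giving the reverse-prenyl isomer, or the aryl silyl ether may be lost at 100 °C. Fallback from 4 to 5: Stille coupling with allyltributylstannane and Pd(PPh3)4 gives 5-allyl-2-(tert-butyldimethylsilyloxy)-4-(methoxymethoxy)benzaldehyde F6, which has no regiochemical question. Cross-metathesis with 2-methylbut-2-ene and the second-generation Grubbs catalyst (H2IMes)(PCy3)Cl2Ru=CHPh then gives 5.

**Step 6.** The chromium oxidant may cleave the very electron-rich styrenyl double bond back to aldehyde 5 instead of transferring oxygen. Fallback from 6 to 7: Hg(OAc)2 in aqueous THF hydrolyses the enol ether to 2-[2-(tert-butyldimethylsilyloxy)-4-(methoxymethoxy)-5-(3-methylbut-2-en-1-yl)phenyl]acetaldehyde F7. Chlorite oxidation (NaClO2, NaH2PO4, 2-methylbut-2-ene) gives the arylacetic acid F8, and trimethylsilyldiazomethane gives 7.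

**Step 13.** Displacement at the beta-branched, beta-silyloxy carbon may be too slow, so that the triflate decomposes or the aryl silyl group migrates to the enolate first. Fallback from 15 and 7 to 17: Dess–Martin oxidation of 15 gives (2R,3S)-3,7-dimethyl-2-(triisopropylsilyloxy)-3-(trimethylsilyloxy)oct-6-enal F9. Aldol addition of the lithium enolate of 7 gives the beta-hydroxy ester F10. Dehydration with methyl N-(triethylammoniosulfonyl)carbamate (Burgess reagent) gives the 2-aryl enoate F11, and conjugate reduction with [(Ph3P)CuH]6 gives 17, which the acid work-up of step 13 converts into 18.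

**Step 14.** Acyl transfer to the hindered tertiary alkoxide may be slow, so that deprotonation at C11 or cleavage of the aryl silyl ether by the methoxide released takes over. Fallback from 18 to 19, activating the acid instead of the alcohol: Me3SnOH in 1,2-dichloroethane at 80 °C hydrolyses the methyl ester to the hydroxy acid F12. Yamaguchi lactonisation (2,4,6-trichlorobenzoyl chloride, Et3N, then DMAP) gives 19.

**Step 21.** The silyl triflate may attack the enol ether at C11, and the C10 oxocarbenium ion would then be hydrolysed, opening ring D. Fallback from 31 to 33, accepting that opening: 2 M HCl in THF at 40 °C cleaves both acetals and hydrates the enol ether to the hemiketal diphenol F13, which is in equilibrium with its open hydroxy ketone. Pyridinium p-toluenesulfonate with molecular sieves, as in step 19, closes it again to 33.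

## Further compounds

F1 | step 19 | 1-bromo-2-chloro-4-(methoxymethoxy)benzene | COCOc1ccc(Br)c(Cl)c1
F2 | step 19 | [2-chloro-4-(methoxymethoxy)phenyl]magnesium bromide | COCOc1ccc([Mg]Br)c(Cl)c1
F3 | step 19 | (5S,6S)-3-[2-(tert-butyldimethylsilyloxy)-4-(methoxymethoxy)-5-(3-methylbut-2-en-1-yl)phenyl]-2-[2-chloro-4-(methoxymethoxy)phenyl]-6-methyl-6-(4-methylpent-3-en-1-yl)-5-(triisopropylsilyloxy)oxan-2-ol | CC(C)=CCC[C@]1(C)OC(O)(c2ccc(OCOC)cc2Cl)C(C[C@@H]1O[Si](C(C)C)(C(C)C)C(C)C)c1cc(CC=C(C)C)c(OCOC)cc1O[Si](C)(C)C(C)(C)C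
F4 | step 19 | (2S,3S)-5-[2-(tert-butyldimethylsilyloxy)-4-(methoxymethoxy)-5-(3-methylbut-2-en-1-yl)phenyl]-6-[2-chloro-4-(methoxymethoxy)phenyl]-2-methyl-2-(4-methylpent-3-en-1-yl)-3-(triisopropylsilyloxy)-3,4-dihydro-2H-pyran | CC(C)=CCC[C@]1(C)OC(c2ccc(OCOC)cc2Cl)=C(C[C@@H]1O[Si](C(C)C)(C(C)C)C(C)C)c1cc(CC=C(C)C)c(OCOC)cc1O[Si](C)(C)C(C)(C)C
F5 | step 19 | 2-[(2S,3S)-6-[2-chloro-4-(methoxymethoxy)phenyl]-2-methyl-2-(4-methylpent-3-en-1-yl)-3-(triisopropylsilyloxy)-3,4-dihydro-2H-pyran-5-yl]-5-(methoxymethoxy)-4-(3-methylbut-2-en-1-yl)phenol | CC(C)=CCC[C@]1(C)OC(c2ccc(OCOC)cc2Cl)=C(C[C@@H]1O[Si](C(C)C)(C(C)C)C(C)C)c1cc(CC=C(C)C)c(OCOC)cc1O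
F6 | step 4 | 5-allyl-2-(tert-butyldimethylsilyloxy)-4-(methoxymethoxy)benzaldehyde | O=Cc1cc(CC=C)c(OCOC)cc1O[Si](C)(C)C(C)(C)C
F7 | step 6 | 2-[2-(tert-butyldimethylsilyloxy)-4-(methoxymethoxy)-5-(3-methylbut-2-en-1-yl)phenyl]acetaldehyde | O=CCc1cc(CC=C(C)C)c(OCOC)cc1O[Si](C)(C)C(C)(C)C
F8 | step 6 | 2-[2-(tert-butyldimethylsilyloxy)-4-(methoxymethoxy)-5-(3-methylbut-2-en-1-yl)phenyl]acetic acid | OC(=O)Cc1cc(CC=C(C)C)c(OCOC)cc1O[Si](C)(C)C(C)(C)C
F9 | step 13 | (2R,3S)-3,7-dimethyl-2-(triisopropylsilyloxy)-3-(trimethylsilyloxy)oct-6-enal | CC(C)=CCC[C@](C)(O[Si](C)(C)C)[C@@H](O[Si](C(C)C)(C(C)C)C(C)C)C=O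
F10 | step 13 | methyl (4S,5S)-2-[2-(tert-butyldimethylsilyloxy)-4-(methoxymethoxy)-5-(3-methylbut-2-en-1-yl)phenyl]-3-hydroxy-5,9-dimethyl-4-(triisopropylsilyloxy)-5-(trimethylsilyloxy)dec-8-enoate (C2 and C3 epimers) | CC(C)=CCC[C@](C)(O[Si](C)(C)C)[C@@H](O[Si](C(C)C)(C(C)C)C(C)C)C(O)C(C(=O)OC)c1cc(CC=C(C)C)c(OCOC)cc1O[Si](C)(C)C(C)(C)C
F11 | step 13 | methyl (4S,5S)-2-[2-(tert-butyldimethylsilyloxy)-4-(methoxymethoxy)-5-(3-methylbut-2-en-1-yl)phenyl]-5,9-dimethyl-4-(triisopropylsilyloxy)-5-(trimethylsilyloxy)deca-2,8-dienoate (E/Z mixture at C2) | CC(C)=CCC[C@](C)(O[Si](C)(C)C)[C@@H](O[Si](C(C)C)(C(C)C)C(C)C)C=C(C(=O)OC)c1cc(CC=C(C)C)c(OCOC)cc1O[Si](C)(C)C(C)(C)C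
F12 | step 14 | (4S,5S)-2-[2-(tert-butyldimethylsilyloxy)-4-(methoxymethoxy)-5-(3-methylbut-2-en-1-yl)phenyl]-5-hydroxy-5,9-dimethyl-4-(triisopropylsilyloxy)dec-8-enoic acid (C2 epimers) | CC(C)=CCC[C@](C)(O)[C@@H](O[Si](C(C)C)(C(C)C)C(C)C)CC(C(=O)O)c1cc(CC=C(C)C)c(OCOC)cc1O[Si](C)(C)C(C)(C)C
F13 | step 21 | (2'S,3'S)-2'-methyl-2'-(4-methylpent-3-en-1-yl)-2-(3-methylbut-2-en-1-yl)-3'-(triisopropylsilyloxy)-10,11,3',4'-tetrahydro-2'H-pyrano[2',3':10,11]dibenzo[b,f]oxepine-3,7,10-triol (C10 and C11 epimers) | CC(C)=CCC[C@]1(C)OC2(O)C(C[C@@H]1O[Si](C(C)C)(C(C)C)C(C)C)c1cc(CC=C(C)C)c(O)cc1Oc1cc(O)ccc12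
A1 | alternative 1 | (3S,4S)-3-(tert-butyldimethylsilyloxy)-1-[2,4-dihydroxy-5-(3-methylbut-2-en-1-yl)phenyl]-4-hydroxy-4,8-dimethylnon-7-en-1-one | CC(C)=CCC[C@](C)(O)[C@@H](O[Si](C)(C)C(C)(C)C)CC(=O)c1cc(CC=C(C)C)c(O)cc1O
A2 | alternative 1 | (9S,10S)-9-(tert-butyldimethylsilyloxy)-10-hydroxy-1,1-dimethoxy-10,14-dimethyl-2-(3-methylbut-2-en-1-yl)pentadec-13-ene-3,5,7-trione | CC(C)=CCC[C@](C)(O)[C@@H](O[Si](C)(C)C(C)(C)C)CC(=O)CC(=O)CC(=O)C(CC=C(C)C)C(OC)OC
A3 | alternative 2 | (2'S,3'S)-3,7-bis(methoxymethoxy)-2'-methyl-2'-(4-methylpent-3-en-1-yl)-2-(3-methylbut-2-en-1-yl)-3'-(4,4,5,5-tetramethyl-1,3,2-dioxaborolan-2-yl)-3',4'-dihydro-2'H-pyrano[2',3':10,11]dibenzo[b,f]oxepine | CC(C)=CCC[C@]1(C)OC2=C(C[C@@H]1B1OC(C)(C)C(C)(C)O1)c1cc(CC=C(C)C)c(OCOC)cc1Oc1cc(OCOC)ccc12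
A4 | alternative 2 | 3,7-bis(methoxymethoxy)-11-methylidene-2-(3-methylbut-2-en-1-yl)dibenzo[b,f]oxepin-10(11H)-one | C=C1C(=O)c2ccc(OCOC)cc2Oc2cc(OCOC)c(CC=C(C)C)cc21
A5 | alternative 2 | 2-[(1Z)-2,6-dimethylhepta-1,5-dien-1-yl]-4,4,5,5-tetramethyl-1,3,2-dioxaborolane | CC(C)=CCC/C(C)=C\B1OC(C)(C)C(C)(C)O1
A6 | alternative 3 | (2'S,3'S)-3,3'-bis(tert-butyldimethylsilyloxy)-2'-methyl-2'-(4-methylpent-3-en-1-yl)-2-(3-methylbut-2-en-1-yl)-3',4'-dihydro-2'H-pyrano[2',3':10,11]dibenzo[b,f]oxepin-7-yl 2,2-dimethylpropanoate | CC(C)=CCC[C@]1(C)OC2=C(C[C@@H]1O[Si](C)(C)C(C)(C)C)c1cc(CC=C(C)C)c(O[Si](C)(C)C(C)(C)C)cc1Oc1cc(OC(=O)C(C)(C)C)ccc12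
A7 | alternative 3 | 6-(tert-butyldimethylsilyloxy)-9-[(3S,4S)-3-(tert-butyldimethylsilyloxy)-4-hydroxy-4,8-dimethylnon-7-en-1-ylidene]-7-(3-methylbut-2-en-1-yl)-9H-xanthen-3-yl 2,2-dimethylpropanoate | CC(C)=CCC[C@](C)(O)[C@@H](O[Si](C)(C)C(C)(C)C)CC=C1c2cc(CC=C(C)C)c(O[Si](C)(C)C(C)(C)C)cc2Oc2cc(OC(=O)C(C)(C)C)ccc21
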